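## The problem

The target is a (1(10)Z,4Z)-germacradiene, and germacrane locants are used for every intermediate below. The ring is C1=C10(CH3)–C9–C8–C7–C6–C5=C4(CH3)–C3–C2, with C6 (R) carrying a free allylic hydroxyl, C7 (S) the isopropyl group and C8 (R) the vanillate ester.

A synthesis has to solve four things. First, a ten-membered carbocycle must be made, the ring size least favourable to direct cyclisation. Second, both trisubstituted alkenes must be Z. Third, the stereotriad C6–C7–C8 must be set. C7 is the pivot: once it is fixed in absolute terms, C6 oxygen can be introduced anti to the isopropyl group, and C8 can be set by 1,2-induction from C7 in a ketone reduction. Fourth, the two secondary oxygens must be told apart, so that only O8 is acylated.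

The skeleton tolerates little. A cyclodeca-1,5-diene cyclises transannularly with acid. A C8 ketone flanked by C7–H and a C6 oxygen epimerises or eliminates with base. The C8 ketone is also β,γ-unsaturated towards C10=C1.

The feature that opens the problem is that C4 and C8 face each other across the ring. A C4–C8 bond turns the ten-membered ring into a cis-fused bicyclo[5.3.0]decene. C5, C6 and C7 then sit on a cyclopentane, C1=C10 sits in a cycloheptene (necessarily Z), and O8–C8–C4–C5–X is the 1,3-array of a heterolytic fragmentation.

## Retrosynthesis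

**Protecting groups and ester.** Target 26 is taken back to bis-silyl ether 25, so that one buffered fluoride step frees both the phenol and the C6 hydroxyl. Cutting the C8–O acyl bond of 25 gives alcohol 20 and 4-O-silyl vanillic acid 23, which comes from vanillic acid 21 in one operation. Leaving C6 silylated until the end is what differentiates the two carbinols; no selective acylation of a diol is asked for.

**C8 carbinol.** Alcohol 20 comes from ketone 19 by hydride reduction. The cut is made here because the ring-forming step delivers C8 as a carbonyl. The forward reaction must deliver hydride to the outer face of the ring with the C7–C6 bond anti to the incoming hydride (Felkin–Anh), which gives the 8R alcohol.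

**C4–C8 bond (key disconnection).** Reconnecting C4 to C8 in 19 and placing a sulfonate on C5 gives mesylate 17, a cis-fused hydroazulene whose C8 oxygen is masked as a trimethylsilyl ether. Fluoride releases alkoxide 18, which fragments to 19. Against a direct ten-membered ring closure this has three advantages: no medium ring has to be closed, both alkene geometries are dictated by the bicycle, and C6 and C7 are installed on a rigid five-membered ring. Two conditions are asked of 17:

- The mesylate must be cis to C3 (trans to the C4 methyl), so that C3 ends cis to C6 on the new alkene.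
- The ring fusion must be cis. Only then can the cyclopentane twist so that the C5–O bond lies anti to C4–C8. A trans-fused isomer locks that oxygen gauche.

**C5 mesylate.** 17 comes from alcohol 16, and 16 from ketone 15 by hydride attack on the convex face, anti to the neighbouring C6 silyloxy group. C5 is the only carbonyl at this stage, so no chemoselectivity is needed.

**C1=C10.** Opening the cycloheptene of 15 by ring-closing metathesis leads to diene 14, which carries a butenyl group on C4 and a methallyl group on C8, cis on adjacent fully substituted carbons. This is a routine closure and the ring enforces the Z geometry.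

**C6 oxygen and C8–C9 bond.** The α-silyloxy ketone of 14 is the Rubottom product of silyl enol ether 13. 13 comes from ketone 9 by addition of the methallyl Grignard reagent 11 (made from chloride 10) and silylation of the resulting alkoxide 12 in the same flask. The order matters. While C5 is masked as its enol ether, C8 is the only carbonyl, so the organometallic has no choice. Oxidising first would leave two ketones, and the α-silyloxy ketone C5 would be the more electrophilic. Capping O8 as a trimethylsilyl ether does three jobs: it removes a hydroxyl that could direct the peracid to the wrong face, it blocks silyl transfer and retro-aldol chemistry, and it later serves as the trigger for the fragmentation.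

**C7–isopropyl bond.** 9 is the silyl-trapped product of a copper-catalysed enantioselective conjugate addition of diisopropylzinc 7 to the prochiral enedione 6. This single step sets C7 absolutely and, through attack anti to the butenyl chain, sets C4 relative to C7. It also delivers the enolate at C5, exactly where masking is needed.

**Enedione.** 6 is the dehydrogenation product of dione 4, which arises by methylenation of aldehyde 3, the Michael adduct of 2-methylcyclopentane-1,3-dione 1 and acrolein 2.

## Roads not taken

**Alternative 1:** [2,3]-Wittig ring contraction. The cut is the C6–C7 bond. The forward step deprotonates C6 of the thirteen-membered bis-allylic ether A1 (C6H2–O–C12H2–C11(CH3)=C7, with the C8 silyl ether in place). The carbanion shifts onto C7 and contracts the ring to A2, a ten-membered dienediol derivative with a free C6 hydroxyl, a C7 isopropenyl group and a silylated O8.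

- Merits: the C6–C7 bond, both of its stereocentres and the carbocycle arise in one step. Both ring alkenes are carried in intact. The two oxygens emerge already differentiated.
- Weak points: A1 needs three geometrically defined trisubstituted alkenes and a macrocyclic etherification. C12 is also allylic and α to oxygen, so the site of lithiation is not secured. The relative configuration of C6/C7 to C8 depends on the folding of a flexible thirteen-membered ring. The isopropenyl group must later be hydrogenated in the presence of two ring alkenes, and the protecting groups must be exchanged because the free hydroxyl is on C6 and not on C8.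
- Comparison: this road is better at creating C6 and C7 together and at differentiating the oxygens. The chosen plan sets against it a ring-forming step whose outcome is fixed by a rigid bicycle, not by a macrocyclic conformation.

**Alternative 2:** sulfone alkylation closing C2–C3. The cut is the C2–C3 bond. The open-chain chloro sulfone A3 carries the complete C6–C7–C8 triad and both Z alkenes. Its α-sulfonyl allyl carbanion at C2 displaces the allylic chloride at C3 to give the cyclic sulfone A4.

- Merits: the stereotriad is built by acyclic aldol-type chemistry with high confidence. C8 is fixed from the start, and O6 and O8 carry orthogonal groups. In these respects it is better than the chosen plan, which must set C8 late by reduction of a medium-ring ketone.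
- Weak points: a ten-membered ring must be closed directly, at high dilution, against oligomerisation and SN2′ or γ-alkylation. Two Z trisubstituted alkenes must be made stereoselectively in an open chain. Reductive desulfonylation next to C1=C10 can move or scramble that alkene. The linear sequence to A3 is long.
- Comparison: the chosen plan answers the ring-size and alkene-geometry problems structurally, at the price of one stereocentre set late.

**Alternative 3:** two-carbon ring expansion. The cut is the C8–C9 bond. The potassium alkoxide of the cyclooctadienol A5, whose carbinol C6 bears the C7(isopropyl)=C8H2 alkenyl group, undergoes an anionic 1,3-shift of C9 from C6 to C8 and gives the cyclodecadienone A6.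

- Merits: it is by far the shortest access to the Z,Z ten-membered skeleton, since both alkene geometries are inherited from an eight-membered ring that is easy to make. On step count to the carbocycle it beats the chosen plan clearly.
- Weak points: A6 has the ketone at C6, conjugated with C4=C5, and no oxygen at C8, which is an unactivated methylene. C7 is formed by protonation and is racemic. A competing [3,3] shift through C10=C1 gives an isomeric eight-membered ketone. Introducing O8, reducing C6 and controlling three stereocentres on a flexible ring would cost more than the expansion saves.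
- Comparison: the chosen plan is longer to the ring but arrives with C6, C7 and the C8 oxygen in place and in one enantiomeric series.

Key step: step 10

Assumption: the sense of induction of the copper–phosphoramidite catalyst on enedione 6 is taken to be the one that makes C7 S; if the opposite sense is found, the enantiomeric ligand is used and nothing else changes.

## Route

Step 1
Reactants: 1 2-methylcyclopentane-1,3-dione; 2 acrolein
Product: 3 3-(1-methyl-2,5-dioxocyclopentyl)propanal
Conditions: H2O, rt
Reagents that add atoms: none
Why: Michael addition of the enolised 1,3-dione to acrolein; C-alkylation at C2 is the only productive path and creates the future C4 quaternary carbon with C3–C1 attached.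

Step 2
Reactants: 3 3-(1-methyl-2,5-dioxocyclopentyl)propanal
Product: 4 2-(but-3-en-1-yl)-2-methylcyclopentane-1,3-dione
Conditions: Ph3PCH3Br, KOt-Bu, THF, 0 °C; then 3, −78 → 0 °C
Reagents that add atoms: methyltriphenylphosphonium bromide, C[P+](c1ccccc1)(c1ccccc1)c1ccccc1.[Br-]
Why: Wittig methylenation; the aldehyde reacts far faster than the two ketones, which flank a quaternary carbon, so one equivalent of ylide at low temperature is chemoselective.

Step 3
Reactants: 4 2-(but-3-en-1-yl)-2-methylcyclopentane-1,3-dione
Product: 6 2-(but-3-en-1-yl)-2-methylcyclopent-4-ene-1,3-dione, via trimethylsilyl enol ether 5 (not isolated)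
Conditions: Me3SiOTf, Et3N, CH2Cl2, 0 °C; then Pd(OAc)2, MeCN, rt
Reagents that add atoms: none
Why: Saegusa–Ito oxidation; enolisation is possible only away from the quaternary carbon, and once the ring alkene is in place no enolisable hydrogen is left, so over-oxidation cannot occur. The remote terminal alkene is a spectator.

Step 4
Reactants: 6 2-(but-3-en-1-yl)-2-methylcyclopent-4-ene-1,3-dione; 7 diisopropylzinc
Product: 9 (2S,5S)-2-(but-3-en-1-yl)-3-(tert-butyldimethylsilyloxy)-2-methyl-5-(propan-2-yl)cyclopent-3-en-1-one, via isopropylzinc enolate 8 (not isolated)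
Conditions: Cu(OTf)2 (2 mol %), BINOL/bis(1-phenylethyl)amine phosphoramidite ligand (4 mol %), toluene, −30 °C; then t-BuMe2SiOTf, −30 → 0 °C
Reagents that add atoms: tert-butyldimethylsilyl trifluoromethanesulfonate, CC(C)(C)[Si](C)(C)OS(=O)(=O)C(F)(F)F
Why: Copper-catalysed enantioselective conjugate addition that desymmetrises a prochiral 2,2-disubstituted cyclopentenedione, a known use of dialkylzinc with phosphoramidite ligands. The ligand chooses the enantiotopic olefin carbon (C7, S), and the alkyl group enters anti to the larger butenyl substituent, which makes isopropyl cis to the C4 methyl. The enolate forms at C5, remote from the new group, and O-silylation masks C5 so that C8 is the only ketone.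

Step 5
Reactants: 9 (2S,5S)-2-(but-3-en-1-yl)-3-(tert-butyldimethylsilyloxy)-2-methyl-5-(propan-2-yl)cyclopent-3-en-1-one; 10 3-chloro-2-methylprop-1-ene
Product: 13 tert-butyl{[(3S,4S,5S)-5-(but-3-en-1-yl)-5-methyl-4-(2-methylprop-2-en-1-yl)-3-(propan-2-yl)-4-(trimethylsilyloxy)cyclopent-1-en-1-yl]oxy}dimethylsilane, via 2-methylallylmagnesium chloride 11 (not isolated), via chloromagnesium alkoxide 12 (not isolated)
Conditions: 10, Mg, THF, 0 °C; 9, THF, −78 °C; then Me3SiOTf, −78 → −30 °C
Reagents that add atoms: trimethylsilyl trifluoromethanesulfonate, C[Si](C)(C)OS(=O)(=O)C(F)(F)F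
Why: Grignard 1,2-addition of an allylic magnesium reagent, which adds through a six-membered transition state faster than it enolises a hindered ketone. The ring is nearly flat and its lower face carries both the C7 isopropyl and the C4 methyl, so attack comes from the face of the butenyl chain and puts C9 cis to C3. Silylation of the alkoxide at low temperature removes a directing hydroxyl and forestalls transfer of the enol silyl group.

Step 6
Reactants: 13 tert-butyl{[(3S,4S,5S)-5-(but-3-en-1-yl)-5-methyl-4-(2-methylprop-2-en-1-yl)-3-(propan-2-yl)-4-(trimethylsilyloxy)cyclopent-1-en-1-yl]oxy}dimethylsilane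
Product: 14 (2R,3S,4S,5S)-2-(but-3-en-1-yl)-5-(tert-butyldimethylsilyloxy)-2-methyl-3-(2-methylprop-2-en-1-yl)-4-(propan-2-yl)-3-(trimethylsilyloxy)cyclopentan-1-one
Conditions: mCPBA (1.05 equiv), NaHCO3, CH2Cl2, −30 → 0 °C
Reagents that add atoms: 3-chloroperoxybenzoic acid, OOC(=O)c1cccc(Cl)c1
Why: Rubottom oxidation; the silyl enol ether is epoxidised much faster than the 1,1-disubstituted and monosubstituted alkenes, and ring opening with 1,4-silyl shift gives the α-silyloxy ketone directly. Oxygen bonds to C6 anti to the adjacent C7 isopropyl group (the same face is further shielded by the C8 silyl ether), which gives the trans C6–O/C7 relationship of the target.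

Step 7
Reactants: 14 (2R,3S,4S,5S)-2-(but-3-en-1-yl)-5-(tert-butyldimethylsilyloxy)-2-methyl-3-(2-methylprop-2-en-1-yl)-4-(propan-2-yl)-3-(trimethylsilyloxy)cyclopentan-1-one
Product: 15 (2S,3S,3aS,8aR)-2-(tert-butyldimethylsilyloxy)-5,8a-dimethyl-3-(propan-2-yl)-3a-(trimethylsilyloxy)-2,3,3a,4,7,8-hexahydroazulen-1(8aH)-one
Conditions: second-generation Grubbs catalyst (H2IMes)(PCy3)Cl2Ru=CHPh (5 mol %), CH2Cl2, 40 °C
Reagents that add atoms: none
Why: Ring-closing metathesis of a monosubstituted with a 1,1-disubstituted alkene held cis on adjacent fully substituted carbons; a trisubstituted cycloheptene results, and its ring size forces C1=C10 to be Z.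

Step 8
Reactants: 15 (2S,3S,3aS,8aR)-2-(tert-butyldimethylsilyloxy)-5,8a-dimethyl-3-(propan-2-yl)-3a-(trimethylsilyloxy)-2,3,3a,4,7,8-hexahydroazulen-1(8aH)-one
Product: 16 (1R,2S,3S,3aS,8aS)-2-(tert-butyldimethylsilyloxy)-5,8a-dimethyl-3-(propan-2-yl)-3a-(trimethylsilyloxy)-1,2,3,3a,4,7,8,8a-octahydroazulen-1-ol
Conditions: i-Bu2AlH, CH2Cl2, −78 °C; aq. potassium sodium tartrate
Reagents that add atoms: none
Why: Hydride 1,2-reduction of the only ketone; the reagent approaches the convex face of the cis-fused bicycle, anti to the adjacent C6 silyloxy group (Felkin–Anh polar model). The C5 hydroxyl therefore ends cis to O6 and cis to C3, and the non-basic aluminium alkoxide does not invite silyl migration.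

Step 9
Reactants: 16 (1R,2S,3S,3aS,8aS)-2-(tert-butyldimethylsilyloxy)-5,8a-dimethyl-3-(propan-2-yl)-3a-(trimethylsilyloxy)-1,2,3,3a,4,7,8,8a-octahydroazulen-1-ol
Product: 17 (1R,2S,3S,3aS,8aS)-2-(tert-butyldimethylsilyloxy)-5,8a-dimethyl-3-(propan-2-yl)-3a-(trimethylsilyloxy)-1,2,3,3a,4,7,8,8a-octahydroazulen-1-yl methanesulfonate
Conditions: MsCl, Et3N, DMAP (cat.), CH2Cl2, 0 °C
Reagents that add atoms: methanesulfonyl chloride, CS(=O)(=O)Cl
Why: Sulfonylation through sulfene, which reaches hindered secondary alcohols; the C5 hydroxyl is the only free one, and a mesylate next to a quaternary carbon is inert to substitution.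

Step 10
Reactants: 17 (1R,2S,3S,3aS,8aS)-2-(tert-butyldimethylsilyloxy)-5,8a-dimethyl-3-(propan-2-yl)-3a-(trimethylsilyloxy)-1,2,3,3a,4,7,8,8a-octahydroazulen-1-yl methanesulfonate
Product: 19 (3Z,7Z,9R,10S)-9-(tert-butyldimethylsilyloxy)-3,7-dimethyl-10-(propan-2-yl)cyclodeca-3,7-dien-1-one, via tetrabutylammonium alkoxide 18 (not isolated)
Conditions: Bu4NF (1.0 equiv), THF, −20 → 0 °C; pH 7 buffer at 0 °C
Reagents that add atoms: none
Why: Fluoride removes the tertiary trimethylsilyl group, and the C8 alkoxide 18 pushes its lone pair into the C4–C8 bond while the C5 mesylate leaves, a concerted heterolytic (Grob or Wharton) fragmentation of a cyclic 1,3-diol monosulfonate, here in the hydroazulene-to-cyclodecenone sense. No ring is closed: cleavage of the bond shared by the five- and seven-membered rings merges them into the ten-membered ring. No stereocentre is created; C4, C5 and C8 become trigonal and C6 and C7 are untouched. The geometry of the new C4=C5 bond follows from the anti-periplanar requirement: the C4 substituent cis to the mesylate (C3) ends cis to C6, which is the Z alkene, and C1=C10 stays Z because it was made inside a seven-membered ring. The alignment is secured by the substrate: with the mesylate cis to C3 on a cis-fused bicycle the cyclopentane can twist until the O–C5–C4–C8 dihedral approaches 160–170°, oxetane formation is excluded by strain, and elimination toward C6 would need attack on a hindered hydrogen. The chemoselectivity needed is cleavage of the tertiary O–SiMe3 bond before the hindered secondary O–Si(t-Bu)Me2 bond, which the difference in silyl lability provides at −20 °C. One equivalent of fluoride ends as Me3SiF and the mesylate salt, so no base remains to epimerise C7, to eliminate the β-silyloxy group or to move C1=C10 into conjugation.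

Step 11
Reactants: 19 (3Z,7Z,9R,10S)-9-(tert-butyldimethylsilyloxy)-3,7-dimethyl-10-(propan-2-yl)cyclodeca-3,7-dien-1-one
Product: 20 (1R,3Z,7Z,9R,10R)-9-(tert-butyldimethylsilyloxy)-3,7-dimethyl-10-(propan-2-yl)cyclodeca-3,7-dien-1-ol
Conditions: LiBH(s-Bu)3, THF, −78 °C; H2O, −78 °C → rt
Reagents that add atoms: none
Why: Felkin–Anh reduction with a bulky hydride; in the reactive conformer the isopropyl group lies near the carbonyl oxygen and the C7–C6 ring bond is perpendicular to the carbonyl plane, so hydride enters from the outer face past the C7 hydrogen and gives the 8R alcohol (O8 cis to isopropyl in the ring sense). The cold quench avoids silyl transfer from O6 to the new alkoxide.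

Step 12
Reactants: 21 vanillic acid
Product: 23 4-(tert-butyldimethylsilyloxy)-3-methoxybenzoic acid, via silyl ester silyl ether 22 (not isolated)
Conditions: t-BuMe2SiCl, imidazole, DMF, rt; then AcOH–THF–H2O, rt
Reagents that add atoms: tert-butyldimethylsilyl chloride, CC(C)(C)[Si](C)(C)Cl
Why: Silylation of both acidic hydroxyls followed by selective hydrolysis of the much more labile silyl ester; the aryl silyl ether survives dilute acetic acid.

Step 13
Reactants: 20 (1R,3Z,7Z,9R,10R)-9-(tert-butyldimethylsilyloxy)-3,7-dimethyl-10-(propan-2-yl)cyclodeca-3,7-dien-1-ol; 23 4-(tert-butyldimethylsilyloxy)-3-methoxybenzoic acid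
Product: 25 (1R,3Z,7Z,9R,10R)-9-(tert-butyldimethylsilyloxy)-3,7-dimethyl-10-(propan-2-yl)cyclodeca-3,7-dien-1-yl 4-(tert-butyldimethylsilyloxy)-3-methoxybenzoate, via acid chloride 24 (not isolated)
Conditions: 23, (COCl)2, DMF (cat.), CH2Cl2, 0 °C → rt, evaporate; then 20, Et3N, DMAP, CH2Cl2, 0 °C → rt
Reagents that add atoms: none
Why: Acid chloride formation and DMAP-catalysed acylation (nucleophilic catalysis) of the only free hydroxyl; no alkoxide is generated, so the C6 silyl ether stays in place and the diene sees no acid.

Step 14
Reactants: 25 (1R,3Z,7Z,9R,10R)-9-(tert-butyldimethylsilyloxy)-3,7-dimethyl-10-(propan-2-yl)cyclodeca-3,7-dien-1-yl 4-(tert-butyldimethylsilyloxy)-3-methoxybenzoate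
Product: 26 (1R,3Z,7Z,9R,10S)-9-hydroxy-3,7-dimethyl-10-(propan-2-yl)cyclodeca-3,7-dien-1-yl 4-hydroxy-3-methoxybenzoate (the target, germacrane descriptors 6R,7S,8R)
Conditions: Bu4NF, AcOH (1:1), THF, 0 °C → rt
Reagents that add atoms: none
Why: Fluoride desilylation; the aryl silyl ether goes first and the hindered allylic C6 ether follows. Acetic acid buffering keeps the medium from promoting 1,3-acyl shift from O8 to O6, and no strong acid is present that could trigger transannular cyclisation of the diene.

## Compound list

1 | 2-methylcyclopentane-1,3-dione | CC1C(=O)CCC1=O | starting material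
2 | acrolein | C=CC=O | starting material
3 | 3-(1-methyl-2,5-dioxocyclopentyl)propanal | CC1(CCC=O)C(=O)CCC1=O | intermediate
4 | 2-(but-3-en-1-yl)-2-methylcyclopentane-1,3-dione | CC1(CCC=C)C(=O)CCC1=O | intermediate
5 | 2-(but-3-en-1-yl)-2-methyl-3-(trimethylsilyloxy)cyclopent-3-en-1-one (racemic) | C=CCCC1(C)C(=O)CC=C1O[Si](C)(C)C | intermediate
6 | 2-(but-3-en-1-yl)-2-methylcyclopent-4-ene-1,3-dione | C=CCCC1(C)C(=O)C=CC1=O | intermediate
7 | diisopropylzinc | CC(C)[Zn]C(C)C | starting material
8 | isopropylzinc enolate corresponding to 9 (O–Zn–CH(CH3)2 in place of the silyl ether, same configuration) | C=CCC[C@@]1(C)C(O[Zn]C(C)C)=C[C@H](C(C)C)C1=O | intermediate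
9 | (2S,5S)-2-(but-3-en-1-yl)-3-(tert-butyldimethylsilyloxy)-2-methyl-5-(propan-2-yl)cyclopent-3-en-1-one | C=CCC[C@@]1(C)C(O[Si](C)(C)C(C)(C)C)=C[C@H](C(C)C)C1=O | intermediate
10 | 3-chloro-2-methylprop-1-ene | C=C(C)CCl | starting material
11 | 2-methylallylmagnesium chloride | C=C(C)C[Mg]Cl | intermediate
12 | chloromagnesium alkoxide corresponding to 13 (O–MgCl in place of O–SiMe3 on C8, same configuration) | C=CCC[C@@]1(C)C(O[Si](C)(C)C(C)(C)C)=C[C@H](C(C)C)[C@@]1(O[Mg]Cl)CC(C)=C | intermediate
13 | tert-butyl{[(3S,4S,5S)-5-(but-3-en-1-yl)-5-methyl-4-(2-methylprop-2-en-1-yl)-3-(propan-2-yl)-4-(trimethylsilyloxy)cyclopent-1-en-1-yl]oxy}dimethylsilane | C=CCC[C@@]1(C)C(O[Si](C)(C)C(C)(C)C)=C[C@H](C(C)C)[C@@]1(O[Si](C)(C)C)CC(C)=C | intermediate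
14 | (2R,3S,4S,5S)-2-(but-3-en-1-yl)-5-(tert-butyldimethylsilyloxy)-2-methyl-3-(2-methylprop-2-en-1-yl)-4-(propan-2-yl)-3-(trimethylsilyloxy)cyclopentan-1-one | C=CCC[C@@]1(C)C(=O)[C@@H](O[Si](C)(C)C(C)(C)C)[C@H](C(C)C)[C@@]1(O[Si](C)(C)C)CC(C)=C | intermediate
15 | (2S,3S,3aS,8aR)-2-(tert-butyldimethylsilyloxy)-5,8a-dimethyl-3-(propan-2-yl)-3a-(trimethylsilyloxy)-2,3,3a,4,7,8-hexahydroazulen-1(8aH)-one (cis-fused) | O=C1[C@@H](O[Si](C)(C)C(C)(C)C)[C@H](C(C)C)[C@@]2(O[Si](C)(C)C)C/C(C)=C\CC[C@]21C | intermediate
16 | (1R,2S,3S,3aS,8aS)-2-(tert-butyldimethylsilyloxy)-5,8a-dimethyl-3-(propan-2-yl)-3a-(trimethylsilyloxy)-1,2,3,3a,4,7,8,8a-octahydroazulen-1-ol | [C@H]1(O)[C@@H](O[Si](C)(C)C(C)(C)C)[C@H](C(C)C)[C@@]2(O[Si](C)(C)C)C/C(C)=C\CC[C@]21C | intermediate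
17 | (1R,2S,3S,3aS,8aS)-2-(tert-butyldimethylsilyloxy)-5,8a-dimethyl-3-(propan-2-yl)-3a-(trimethylsilyloxy)-1,2,3,3a,4,7,8,8a-octahydroazulen-1-yl methanesulfonate | [C@H]1(OS(C)(=O)=O)[C@@H](O[Si](C)(C)C(C)(C)C)[C@H](C(C)C)[C@@]2(O[Si](C)(C)C)C/C(C)=C\CC[C@]21C | intermediate
18 | tetrabutylammonium alkoxide corresponding to 17 (O⁻ in place of O–SiMe3 on C8, same configuration) | [C@H]1(OS(C)(=O)=O)[C@@H](O[Si](C)(C)C(C)(C)C)[C@H](C(C)C)[C@@]2([O-])C/C(C)=C\CC[C@]21C.CCCC[N+](CCCC)(CCCC)CCCC | intermediate
19 | (3Z,7Z,9R,10S)-9-(tert-butyldimethylsilyloxy)-3,7-dimethyl-10-(propan-2-yl)cyclodeca-3,7-dien-1-one | O=C1C/C(C)=C\CC/C(C)=C\[C@@H](O[Si](C)(C)C(C)(C)C)[C@@H]1C(C)C | intermediate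
20 | (1R,3Z,7Z,9R,10R)-9-(tert-butyldimethylsilyloxy)-3,7-dimethyl-10-(propan-2-yl)cyclodeca-3,7-dien-1-ol | O[C@@H]1C/C(C)=C\CC/C(C)=C\[C@@H](O[Si](C)(C)C(C)(C)C)[C@@H]1C(C)C | intermediate
21 | vanillic acid (4-hydroxy-3-methoxybenzoic acid) | COc1cc(C(=O)O)ccc1O | starting material
22 | tert-butyldimethylsilyl 4-(tert-butyldimethylsilyloxy)-3-methoxybenzoate | COc1cc(C(=O)O[Si](C)(C)C(C)(C)C)ccc1O[Si](C)(C)C(C)(C)C | intermediate
23 | 4-(tert-butyldimethylsilyloxy)-3-methoxybenzoic acid | COc1cc(C(=O)O)ccc1O[Si](C)(C)C(C)(C)C | intermediate
24 | 4-(tert-butyldimethylsilyloxy)-3-methoxybenzoyl chloride | COc1cc(C(=O)Cl)ccc1O[Si](C)(C)C(C)(C)C | intermediate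
25 | (1R,3Z,7Z,9R,10R)-9-(tert-butyldimethylsilyloxy)-3,7-dimethyl-10-(propan-2-yl)cyclodeca-3,7-dien-1-yl 4-(tert-butyldimethylsilyloxy)-3-methoxybenzoate | COc1cc(C(=O)O[C@@H]2C/C(C)=C\CC/C(C)=C\[C@@H](O[Si](C)(C)C(C)(C)C)[C@@H]2C(C)C)ccc1O[Si](C)(C)C(C)(C)C | intermediate
26 | (1R,3Z,7Z,9R,10S)-9-hydroxy-3,7-dimethyl-10-(propan-2-yl)cyclodeca-3,7-dien-1-yl 4-hydroxy-3-methoxybenzoate | COc1cc(C(=O)O[C@@H]2C/C(C)=C\CC/C(C)=C\[C@@H](O)[C@@H]2C(C)C)ccc1O | target

## Step count and risks

Total: 14 steps. Longest linear sequence: 13 steps (steps 1–11, 13 and 14); step 12 prepares the acid.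

**Step 10 (key step).** What is most likely to go wrong is erosion after the fragmentation, not the fragmentation itself: fluoride or the transient alkoxide may attack the C6 silyl ether, or act as a base on the product, causing E1cB loss of silanol across C6–C7, epimerisation at C7 or migration of C1=C10 into conjugation. Incomplete anti alignment would show up as sluggish reaction with competing elimination toward C6.
Fallback: a fragmentation that needs no alkoxide and no fluoride. It sets out from 16. Methanolysis (K2CO3, MeOH, 0 °C) of the trimethylsilyl ether gives the bicyclic diol F1. Treatment with Tf2O and 2,6-lutidine in CH2Cl2 at −78 °C sulfonylates only the secondary hydroxyl. The triflate F2 formed in the flask is a far better leaving group, so the neutral tertiary hydroxyl suffices as the push and the fragmentation proceeds under amine buffering. It returns to the route at 19.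

**Step 4.** Three processes are uncertain: the enantioselectivity of transfer of a secondary alkyl group from zinc, the discrimination between methyl and butenyl at C4 (a wrong C4/C7 relationship would later give the 4E alkene), and complete O-silylation of the zinc enolate.
Fallback: set C4 by reduction and C7 by 1,2-induction, with no catalytic conjugate addition. It sets out from 4.

- CBS reduction (oxazaborolidine, BH3·SMe2) desymmetrises the dione to hydroxy ketone F3, with the hydroxyl cis to the butenyl chain.
- Silylation (Et3SiCl, imidazole) gives F4.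
- Dehydrogenation with IBX gives the 4-silyloxycyclopentenone F5.
- i-PrMgCl with catalytic CuBr·SMe2 and Me3SiCl adds trans to the neighbouring silyloxy group and gives F6 after aqueous work-up.
- CrO3/H2SO4 in acetone removes the triethylsilyl group and oxidises the carbinol to diketone F7.
- Soft enolisation (t-BuMe2SiOTf, Et3N, −78 °C) silylates the less hindered C5 carbonyl toward its methylene and returns to the route at 9.

**Step 5.** Allylic magnesium reagents are very reactive and can show low facial selectivity. A C8 epimer would lead to a trans-fused bicycle in which the mesylate cannot reach the anti arrangement. Transfer of the enol silyl group to the new alkoxide and incomplete capping are further risks.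
Fallback: replace the allylmetal by two more discriminating steps. It sets out from 9. Dimethylsulfonium methylide (Me3SI, n-BuLi, THF, −10 °C) adds irreversibly from the face away from isopropyl and gives spiro-epoxide F8. Isopropenylmagnesium bromide with catalytic CuI opens the epoxide at its methylene carbon and gives tertiary alcohol F9 after work-up. Silylation with 1-(trimethylsilyl)imidazole returns to the route at 13.

**Step 6.** The peracid may approach C6 from the isopropyl face if the shielding argument fails, which would give the cis C6/C7 isomer.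
Fallback: thermodynamic control at C6 in place of kinetic control. It sets out from 13. If the Rubottom oxidation delivers the C6 epimer F10, equilibration with DBU in toluene through the C5 enolate moves the silyloxy group trans to isopropyl. C6 is the only enolisable position, and the C8 silyl ether blocks retro-aldol cleavage. It returns to the route at 14.

**Step 11.** The facial preference rests on a conformational argument for a flexible ten-membered ring, and the β-silyloxy group exerts a 1,3-effect that opposes the 1,2-control from C7. Silyl transfer from O6 to the new alkoxide is a second risk.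
Fallback: use the wrong epimer productively. It sets out from 19. If reduction gives mainly the 8S alcohol F11, Mitsunobu esterification with acid 23 (PPh3, diisopropyl azodicarboxylate, toluene) forms the ester with inversion at C8 and returns to the route at 25, with the acid-chloride step no longer needed.

## Further compounds

F1 | step 10 | (1R,2S,3S,3aS,8aS)-2-(tert-butyldimethylsilyloxy)-5,8a-dimethyl-3-(propan-2-yl)-1,2,3,4,7,8-hexahydroazulene-1,3a(8aH)-diol | [C@H]1(O)[C@@H](O[Si](C)(C)C(C)(C)C)[C@H](C(C)C)[C@@]2(O)C/C(C)=C\CC[C@]21C
F2 | step 10 | C5 trifluoromethanesulfonate of F1 (same configuration) | [C@H]1(OS(=O)(=O)C(F)(F)F)[C@@H](O[Si](C)(C)C(C)(C)C)[C@H](C(C)C)[C@@]2(O)C/C(C)=C\CC[C@]21C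
F3 | step 4 | (2R,3R)-2-(but-3-en-1-yl)-3-hydroxy-2-methylcyclopentan-1-one | C=CCC[C@@]1(C)C(=O)CC[C@H]1O
F4 | step 4 | triethylsilyl ether of F3 | C=CCC[C@@]1(C)C(=O)CC[C@H]1O[Si](CC)(CC)CC
F5 | step 4 | 5-(but-3-en-1-yl)-5-methyl-4-(triethylsilyloxy)cyclopent-2-en-1-one (silyloxy cis to butenyl) | C=CCC[C@@]1(C)C(=O)C=C[C@H]1O[Si](CC)(CC)CC
F6 | step 4 | 2-(but-3-en-1-yl)-2-methyl-4-(propan-2-yl)-3-(triethylsilyloxy)cyclopentan-1-one (isopropyl trans to silyloxy and cis to methyl) | C=CCC[C@@]1(C)C(=O)C[C@H](C(C)C)[C@H]1O[Si](CC)(CC)CC
F7 | step 4 | 2-(but-3-en-1-yl)-2-methyl-4-(propan-2-yl)cyclopentane-1,3-dione (isopropyl cis to methyl) | C=CCC[C@@]1(C)C(=O)C[C@H](C(C)C)C1=O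
F8 | step 5 | spiro-epoxide of 9 at C8 (epoxide CH2 cis to butenyl, oxygen cis to isopropyl) | C=CCC[C@@]1(C)C(O[Si](C)(C)C(C)(C)C)=C[C@H](C(C)C)[C@@]12CO2
F9 | step 5 | tertiary alcohol corresponding to 13 (OH in place of O–SiMe3 on C8) | C=CCC[C@@]1(C)C(O[Si](C)(C)C(C)(C)C)=C[C@H](C(C)C)[C@@]1(O)CC(C)=C
F10 | step 6 | C6 epimer of 14 (silyloxy cis to isopropyl) | C=CCC[C@@]1(C)C(=O)[C@H](O[Si](C)(C)C(C)(C)C)[C@H](C(C)C)[C@@]1(O[Si](C)(C)C)CC(C)=C
F11 | step 11 | C8 epimer of 20 | O[C@H]1C/C(C)=C\CC/C(C)=C\[C@@H](O[Si](C)(C)C(C)(C)C)[C@@H]1C(C)C
A1 | alternative 1 | (3E,7Z,11Z)-3,7,11-trimethyl-5-(triethylsilyloxy)-1-oxacyclotrideca-3,7,11-triene, 5R | C1OC/C(C)=C/[C@H](O[Si](CC)(CC)CC)C/C(C)=C\CC/C(C)=C\1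
A2 | alternative 1 | 8-O-triethylsilyl 7-isopropenyl (1(10)Z,4Z)-cyclodecadiene-6,8-diol | CC[Si](CC)(CC)O[C@@H]1C/C(C)=C\CC/C(C)=C\[C@@H](O)[C@@H]1C(C)=C
A3 | alternative 2 | open-chain C3 chloride C2 phenyl sulfone with C6 silyl ether, C7 isopropyl and C8 4-methoxybenzyl ether | O=S(=O)(c1ccccc1)C/C=C(C)\C[C@@H](OCc2ccc(OC)cc2)[C@@H](C(C)C)[C@H](O[Si](C)(C)C(C)(C)C)/C=C(C)\CCl
A4 | alternative 2 | 2-phenylsulfonyl (1(10)Z,4Z)-cyclodecadiene with protected C6 and C8 oxygens | O=S(=O)(c1ccccc1)C1/C=C(C)\C[C@@H](OCc2ccc(OC)cc2)[C@@H](C(C)C)[C@H](O[Si](C)(C)C(C)(C)C)/C=C(C)\C1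
A5 | alternative 3 | (2Z,6Z)-3,7-dimethyl-1-(3-methylbut-1-en-2-yl)cycloocta-2,6-dien-1-ol (racemic) | OC1(C(=C)C(C)C)/C=C(C)\CC/C=C(C)\C1
A6 | alternative 3 | (2Z,6Z)-3,7-dimethyl-10-(propan-2-yl)cyclodeca-2,6-dien-1-one (racemic) | O=C1/C=C(C)\CC/C=C(C)\CCC1C(C)C
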